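The cyclopentenone (C1–C5, guaiane numbering) is carried as a 2-ethylfuran, a masked 1,4-diketone, so the core becomes a cyclohepta[b]furan. Its seven-membered ring (C1, C5–C10) is cut into a three-carbon unit C10–C1–C5 (carbinol carbon plus furan β- and α-carbons) and a four-carbon unit C6–C9 (2-silyloxybutadiene; its oxygen becomes the C8 oxygen). One asymmetric (4+3) cycloaddition of the 1-(3-furyl)ethyl cation with the diene forms C9–C10 and C5–C6 and sets C10. The feature exploited is the C1–C5 edge shared by both rings: as a furan C=C bond it completes the allyl cation. Ester and hydride chemistry then set C7 and C8, and furan oxidation plus aldol condensation reveal the enone.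

Key step: step 3

Numbering: guaiane numbers are kept for all intermediates. C1 is the ring-fusion CH, C2 the CH2, C3 the ketone carbon, C4 the methyl-bearing alkene carbon, C5 the ring-fusion alkene carbon, C6 a CH2, C7 the CH bearing C11 (the oxygenated isopropyl carbon), C8 the CH–O, C9 a CH2 and C10 the CH(CH3). In the furans, C5 and C1 are the fused α- and β-carbons, C2 is the free β-carbon, C3 the ethyl-bearing α-carbon, and the ethyl group is C4 with its methyl.

Assumption: for each chiral catalyst or ligand named, the antipode that gives the configuration drawn is the one used; it is fixed by a first experiment.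

Step 1
Reactants: 1 furan-3-carbaldehyde
Product: 5 5-ethylfuran-3-carbaldehyde, via lithium morpholino alkoxide 2 (not isolated), via 5-lithio amino alkoxide 3 (not isolated), via 5-ethyl amino alkoxide 4 (not isolated)
Conditions: morpholine, n-BuLi, THF, −78 °C; s-BuLi, −78 °C; EtI, −78 °C to rt; H2O
Reagents that add atoms: iodoethane, CCI
Why: Directed metalation through an in situ α-amino alkoxide, in which the morpholine adduct masks the aldehyde and steers s-BuLi to the remote furan α-position, followed by alkylation and hydrolysis, should give the 2,4-disubstituted furan without forming a stereocenter.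

Step 2
Reactants: 5 5-ethylfuran-3-carbaldehyde
Product: 6 rac-1-(5-ethylfuran-3-yl)ethan-1-ol
Conditions: MeMgBr, THF, 0 °C; H2O
Reagents that add atoms: methylmagnesium bromide, C[Mg]Br
Why: Grignard addition to the aldehyde should give the secondary 3-furyl carbinol, used as the racemate because its stereocenter is erased on ionization in step 3.

Step 3
Reactants: 6 rac-1-(5-ethylfuran-3-yl)ethan-1-ol; 7 2-(trimethylsilyloxy)buta-1,3-diene
Product: 9 (4S)-2-ethyl-4-methyl-4,5,7,8-tetrahydro-6H-cyclohepta[b]furan-6-one, via silyl enol ether cycloadduct 8 (not isolated)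
Conditions: chiral IDPi Brønsted acid (BINOL-derived imidodiphosphorimidate, 5 mol %), 7 (3 equiv), toluene, −60 °C, slow addition of 6; then 1 M HCl, THF, 0 °C
Reagents that add atoms: none
Why: Proposed new method: the silylated chiral acid ionizes carbinol 6 to the planar 1-(5-ethylfuran-3-yl)ethyl cation (an allyl cation made of C10, furan C1 and furan C5) held as an ion pair with the confined anion, the enol-ether CH2 (C9) of diene 7 adds to C10, and the 2-silyloxyallyl cation so formed is trapped at C6 by the free furan α-carbon C5 before proton loss restores the furan (concerted-asynchronous or stepwise (4+3) cycloaddition). The closest known reaction types are the (4+3) cycloaddition of furfuryl and indolylmethyl cations with dienes under Lewis or Brønsted acids and its chiral-acid version with indolyl carbinols and dienolsilanes; a 3-furyl secondary carbinol whose carbenium carbon becomes the stereocenter has not been shown. The seven-membered ring closes by attack of the furan α-carbon on the terminus of the oxyallyl cation (intramolecular Friedel–Crafts alkylation, 7-endo in the stepwise picture). The single new stereocenter C10 is set in the first C–C bond formation by the facial bias of the chiral counter-anion, so both enantiomers of 6 should converge on (S)-9. The step needs regioselectivity (C9 to C10, C6 to C5), which the polarity of both partners secures, and chemoselectivity against intermolecular furan alkylation, which the ethyl block on the other α-position, excess diene and slow addition of 6 at low temperature should secure.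

Step 4
Reactants: 9 (4S)-2-ethyl-4-methyl-4,5,7,8-tetrahydro-6H-cyclohepta[b]furan-6-one
Product: 10 methyl (4S)-2-ethyl-4-methyl-6-oxo-5,6,7,8-tetrahydro-4H-cyclohepta[b]furan-7-carboxylate (C7 epimers and enol)
Conditions: NaH (2.5 equiv), (MeO)2CO, THF, 65 °C; then 1 M HCl
Reagents that add atoms: dimethyl carbonate, COC(=O)OC
Why: Claisen-type carbomethoxylation of the ketone enolate under equilibrating conditions should occur at C7, the α-carbon remote from the branched C10, as with 3-substituted cycloalkanones, and the new α-center is labile and deliberately left unset.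

Step 5
Reactants: 10 methyl (4S)-2-ethyl-4-methyl-6-oxo-5,6,7,8-tetrahydro-4H-cyclohepta[b]furan-7-carboxylate
Product: 11 methyl (4S,6R,7S)-2-ethyl-6-hydroxy-4-methyl-5,6,7,8-tetrahydro-4H-cyclohepta[b]furan-7-carboxylate
Conditions: RuCl(p-cymene)(TsDPEN) (2 mol %), HCO2H/Et3N (5:2), CH2Cl2, 30 °C
Reagents that add atoms: none
Why: Noyori–Ikariya asymmetric transfer hydrogenation with dynamic kinetic resolution should let the catalyst fix C8 as R while C7 equilibrates through the enol and is drawn into the cis (7S) β-hydroxy ester, as known for 2-alkoxycarbonylcycloalkanones, and any minor enantiomer carried from step 3 becomes a separable diastereomer here.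

Step 6
Reactants: 11 methyl (4S,6R,7S)-2-ethyl-6-hydroxy-4-methyl-5,6,7,8-tetrahydro-4H-cyclohepta[b]furan-7-carboxylate
Product: 12 (4S,6R,7S)-2-ethyl-7-(2-hydroxypropan-2-yl)-4-methyl-5,6,7,8-tetrahydro-4H-cyclohepta[b]furan-6-ol
Conditions: MeMgBr (5 equiv), CeCl3, THF, −78 to 0 °C; H2O
Reagents that add atoms: methylmagnesium bromide, C[Mg]Br
Why: Double Grignard addition to the ester under weakly basic organocerium-type conditions should give the tertiary carbinol C11 without enolization at C7 or retro-aldol cleavage, and it forms no new stereocenter.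

Step 7
Reactants: 12 (4S,6R,7S)-2-ethyl-7-(2-hydroxypropan-2-yl)-4-methyl-5,6,7,8-tetrahydro-4H-cyclohepta[b]furan-6-ol
Product: 13 (2Z,3S,5R,6S)-5-hydroxy-6-(2-hydroxypropan-2-yl)-3-methyl-2-(2-oxobutylidene)cycloheptan-1-one
Conditions: mCPBA (1.05 equiv), CH2Cl2, 0 °C
Reagents that add atoms: mCPBA, OOC(=O)c1cccc(Cl)c1
Why: Oxidative furan ring opening (epoxidation of the electron-rich trisubstituted furan and ring opening) should unmask the 1,4-dicarbonyl unit as the cis-enedione while the alcohols and the three stereocenters are untouched.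

Step 8
Reactants: 13 (2Z,3S,5R,6S)-5-hydroxy-6-(2-hydroxypropan-2-yl)-3-methyl-2-(2-oxobutylidene)cycloheptan-1-one
Product: 15 (5S,6R,8S,8aR)-6-hydroxy-5-(2-hydroxypropan-2-yl)-3,8-dimethyl-4,5,6,7,8,8a-hexahydroazulen-2(1H)-one, via saturated 1,4-diketone 14 (not isolated)
Conditions: H2 (1 atm), Pd/C, EtOH, rt; filtration; then KOH, EtOH/H2O, 60 °C
Reagents that add atoms: none
Why: Chemoselective hydrogenation of the enedione C=C followed by base-mediated intramolecular aldol condensation (C4 enolate onto the ring ketone C5, since the C6-to-C3 closure would give a strained bridgehead enone) should form the fused 2-methylcyclopentenone, and C1, which is α to the ketone before and γ to the enone after cyclization, should equilibrate to the 1R epimer in which C2 and the pseudo-equatorial C10 methyl are trans.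

Step 9
Reactants: 15 (5S,6R,8S,8aR)-6-hydroxy-5-(2-hydroxypropan-2-yl)-3,8-dimethyl-4,5,6,7,8,8a-hexahydroazulen-2(1H)-one
Product: 16 (5S,6R,8S,8aR)-5-(2-hydroxypropan-2-yl)-3,8-dimethyl-2-oxo-1,2,4,5,6,7,8,8a-octahydroazulen-6-yl 2-methylprop-2-enoate
Conditions: methacrylic anhydride, Et3N, DMAP (cat.), BHT, CH2Cl2, 0 °C
Reagents that add atoms: methacrylic anhydride, C=C(C)C(=O)OC(=O)C(C)=C
Why: DMAP-catalyzed acyl transfer should esterify the secondary C8 hydroxyl and leave the hindered tertiary C11 hydroxyl free, without touching any stereocenter.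

Step 10
Reactants: 16 (5S,6R,8S,8aR)-5-(2-hydroxypropan-2-yl)-3,8-dimethyl-2-oxo-1,2,4,5,6,7,8,8a-octahydroazulen-6-yl 2-methylprop-2-enoate
Product: 17 (5S,6R,8S,8aR)-5-(2-acetoxypropan-2-yl)-3,8-dimethyl-2-oxo-1,2,4,5,6,7,8,8a-octahydroazulen-6-yl 2-methylprop-2-enoate (the target, CNP0318307.1)
Conditions: Ac2O, Sc(OTf)3 (5 mol %), MeCN, −20 °C
Reagents that add atoms: acetic anhydride, CC(=O)OC(C)=O
Why: Lewis-acid-catalyzed acetylation with Sc(OTf)3 and Ac2O should acylate the hindered tertiary alcohol at low temperature without ionization, leaving the methacrylate, the enone and all four stereocenters intact.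

Compound list
1 | furan-3-carbaldehyde | O=Cc1ccoc1 | starting material
2 | lithium (furan-3-yl)(morpholin-4-yl)methanolate | [Li]OC(c1ccoc1)N1CCOCC1 | intermediate
3 | lithium (5-lithiofuran-3-yl)(morpholin-4-yl)methanolate | [Li]OC(c1coc([Li])c1)N1CCOCC1 | intermediate
4 | lithium (5-ethylfuran-3-yl)(morpholin-4-yl)methanolate | [Li]OC(c1coc(CC)c1)N1CCOCC1 | intermediate
5 | 5-ethylfuran-3-carbaldehyde | CCc1cc(C=O)co1 | intermediate
6 | rac-1-(5-ethylfuran-3-yl)ethan-1-ol | CCc1cc(C(C)O)co1 | intermediate
7 | 2-(trimethylsilyloxy)buta-1,3-diene | C=CC(=C)O[Si](C)(C)C | starting material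
8 | {[(4S)-2-ethyl-4-methyl-5,8-dihydro-4H-cyclohepta[b]furan-6-yl]oxy}trimethylsilane | C[Si](C)(C)OC1=CCc2oc(CC)cc2[C@@H](C)C1 | intermediate
9 | (4S)-2-ethyl-4-methyl-4,5,7,8-tetrahydro-6H-cyclohepta[b]furan-6-one | O=C1C[C@H](C)c2cc(CC)oc2CC1 | intermediate
10 | methyl (4S)-2-ethyl-4-methyl-6-oxo-5,6,7,8-tetrahydro-4H-cyclohepta[b]furan-7-carboxylate (C7 epimers and enol) | O=C1C[C@H](C)c2cc(CC)oc2CC1C(=O)OC | intermediate
11 | methyl (4S,6R,7S)-2-ethyl-6-hydroxy-4-methyl-5,6,7,8-tetrahydro-4H-cyclohepta[b]furan-7-carboxylate | O[C@@H]1C[C@H](C)c2cc(CC)oc2C[C@@H]1C(=O)OC | intermediate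
12 | (4S,6R,7S)-2-ethyl-7-(2-hydroxypropan-2-yl)-4-methyl-5,6,7,8-tetrahydro-4H-cyclohepta[b]furan-6-ol | O[C@@H]1C[C@H](C)c2cc(CC)oc2C[C@@H]1C(C)(C)O | intermediate
13 | (2Z,3S,5R,6S)-5-hydroxy-6-(2-hydroxypropan-2-yl)-3-methyl-2-(2-oxobutylidene)cycloheptan-1-one | O[C@@H]1C[C@H](C)/C(=C/C(=O)CC)C(=O)C[C@@H]1C(C)(C)O | intermediate
14 | (3S,5R,6S)-5-hydroxy-6-(2-hydroxypropan-2-yl)-3-methyl-2-(2-oxobutyl)cycloheptan-1-one (C2 epimers) | O[C@@H]1C[C@H](C)C(CC(=O)CC)C(=O)C[C@@H]1C(C)(C)O | intermediate
15 | (5S,6R,8S,8aR)-6-hydroxy-5-(2-hydroxypropan-2-yl)-3,8-dimethyl-4,5,6,7,8,8a-hexahydroazulen-2(1H)-one | O[C@@H]1C[C@H](C)[C@H]2CC(=O)C(C)=C2C[C@@H]1C(C)(C)O | intermediate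
16 | (5S,6R,8S,8aR)-5-(2-hydroxypropan-2-yl)-3,8-dimethyl-2-oxo-1,2,4,5,6,7,8,8a-octahydroazulen-6-yl 2-methylprop-2-enoate | C=C(C)C(=O)O[C@@H]1C[C@H](C)[C@H]2CC(=O)C(C)=C2C[C@@H]1C(C)(C)O | intermediate
17 | (5S,6R,8S,8aR)-5-(2-acetoxypropan-2-yl)-3,8-dimethyl-2-oxo-1,2,4,5,6,7,8,8a-octahydroazulen-6-yl 2-methylprop-2-enoate | C=C(C)C(=O)O[C@@H]1C[C@H](C)[C@H]2CC(=O)C(C)=C2C[C@@H]1C(C)(C)OC(C)=O | target

Total step count: 10. Longest linear sequence: 10 steps (1 to 17); diene 7 is purchased.

Steps most likely to fail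

Step 3 (bears the label). The chiral anion may discriminate the two faces of the planar furylethyl cation poorly, or the cation may be captured by a second furan faster than by the diene, or the ring may fail to close after the first C–C bond. The fallback uses known chemistry, sets out from aldehyde 5 and comes back at ketone 9. Wittig olefination of 5 with Ph3P=CHC(O)SEt should give S-ethyl (2E)-3-(5-ethylfuran-3-yl)prop-2-enethioate F1. Copper-catalyzed asymmetric conjugate addition of MeMgBr (CuBr·SMe2, Josiphos, t-BuOMe, −75 °C) should set C10 and give S-ethyl (3S)-3-(5-ethylfuran-3-yl)butanethioate F2. Thioester–stannane ketone coupling with tributyl(vinyl)stannane (Pd2(dba)3, tri(2-furyl)phosphine, CuOP(O)Ph2, THF, 50 °C) should give (5S)-5-(5-ethylfuran-3-yl)hex-1-en-3-one F3. BF3·OEt2 in CH2Cl2 at −40 °C should then close the seven-membered ring by furan-terminated conjugate addition of the free α-carbon to the vinyl ketone, giving 9.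

Step 5. The transfer hydrogenation may deliver the trans isomer, the catalyst may not override the remote C10 center, or C7 may epimerize too slowly for the dynamic resolution. The fallback sets out from keto ester 10 and comes back at diol 12. Noyori hydrogenation with dynamic kinetic resolution ([RuCl(C6H6)((S)-BINAP)]Cl, H2 100 atm, CH2Cl2, 50 °C) is well established for the trans series and should give methyl (4S,6S,7S)-2-ethyl-6-hydroxy-4-methyl-5,6,7,8-tetrahydro-4H-cyclohepta[b]furan-7-carboxylate F4 with C7 correct. MeMgBr/CeCl3 should give (4S,6S,7S)-2-ethyl-7-(2-hydroxypropan-2-yl)-4-methyl-5,6,7,8-tetrahydro-4H-cyclohepta[b]furan-6-ol F5. Dess–Martin periodinane (buffered) should give (4S,7R)-2-ethyl-7-(2-hydroxypropan-2-yl)-4-methyl-4,5,7,8-tetrahydro-6H-cyclohepta[b]furan-6-one F6. LiBH(s-Bu)3 in THF at −78 °C should attack anti to the bulky C7 substituent and give the cis diol 12.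

Step 7. The free C8 and C11 hydroxyls may add to the newly formed enedione (oxa-Michael addition at C1) or close hemiketals on the C5 ketone, diverting material before hydrogenation and aldol closure. The fallback sets out from diol 12 and comes back at enone diol 15. TESOTf and 2,6-lutidine should silylate both hydroxyls to give triethyl{[(4S,6R,7S)-2-ethyl-4-methyl-7-{2-[(triethylsilyl)oxy]propan-2-yl}-5,6,7,8-tetrahydro-4H-cyclohepta[b]furan-6-yl]oxy}silane F7. mCPBA should give the bis(triethylsilyl) ether of enedione 13 F8. H2 over Pd/C should give the bis(triethylsilyl) ether of diketone 14 F9, and KOH in EtOH the bis(triethylsilyl) ether of enone diol 15 F10. HF·pyridine in THF should then remove both silyl groups to give 15.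

Further compounds
F1 | step 3 | S-ethyl (2E)-3-(5-ethylfuran-3-yl)prop-2-enethioate | CCSC(=O)/C=C/c1coc(CC)c1
F2 | step 3 | S-ethyl (3S)-3-(5-ethylfuran-3-yl)butanethioate | CCSC(=O)C[C@H](C)c1coc(CC)c1
F3 | step 3 | (5S)-5-(5-ethylfuran-3-yl)hex-1-en-3-one | C=CC(=O)C[C@H](C)c1coc(CC)c1
F4 | step 5 | methyl (4S,6S,7S)-2-ethyl-6-hydroxy-4-methyl-5,6,7,8-tetrahydro-4H-cyclohepta[b]furan-7-carboxylate | O[C@H]1C[C@H](C)c2cc(CC)oc2C[C@@H]1C(=O)OC
F5 | step 5 | (4S,6S,7S)-2-ethyl-7-(2-hydroxypropan-2-yl)-4-methyl-5,6,7,8-tetrahydro-4H-cyclohepta[b]furan-6-ol | O[C@H]1C[C@H](C)c2cc(CC)oc2C[C@@H]1C(C)(C)O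
F6 | step 5 | (4S,7R)-2-ethyl-7-(2-hydroxypropan-2-yl)-4-methyl-4,5,7,8-tetrahydro-6H-cyclohepta[b]furan-6-one | O=C1C[C@H](C)c2cc(CC)oc2C[C@@H]1C(C)(C)O
F7 | step 7 | triethyl{[(4S,6R,7S)-2-ethyl-4-methyl-7-{2-[(triethylsilyl)oxy]propan-2-yl}-5,6,7,8-tetrahydro-4H-cyclohepta[b]furan-6-yl]oxy}silane | CC[Si](CC)(CC)O[C@@H]1C[C@H](C)c2cc(CC)oc2C[C@@H]1C(C)(C)O[Si](CC)(CC)CC
F8 | step 7 | bis(triethylsilyl) ether of enedione 13 | CC[Si](CC)(CC)O[C@@H]1C[C@H](C)/C(=C/C(=O)CC)C(=O)C[C@@H]1C(C)(C)O[Si](CC)(CC)CC
F9 | step 7 | bis(triethylsilyl) ether of diketone 14 (C2 epimers) | CC[Si](CC)(CC)O[C@@H]1C[C@H](C)C(CC(=O)CC)C(=O)C[C@@H]1C(C)(C)O[Si](CC)(CC)CC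
F10 | step 7 | bis(triethylsilyl) ether of enone diol 15 | CC[Si](CC)(CC)O[C@@H]1C[C@H](C)[C@H]2CC(=O)C(C)=C2C[C@@H]1C(C)(C)O[Si](CC)(CC)CC
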